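The route builds the benzene ring of the prenylated indole last. Carbons C4–C7 of that indole carry one substituent only, the prenyl group on C7 next to the ring-fusion carbon C7a. C7 corresponds to the carbon alpha to the lactone carbonyl of a pyrano[4,3-b]pyrrol-6(1H)-one, where prenyl is introduced by simple enolate alkylation. The precursor is thus an N-acetyl 7-prenylpyranopyrrolone that already bears the tetramethoxyphenyl–indole unit on C3. Heating it with phenyl vinyl sulfoxide joins two CH carbons to C4 and C7, expels CO2 and PhSOH and gives the complete indole in one operation. Oxidative demethylation to the quinone and methanolysis of both N-acetyl groups finish the synthesis.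

Key step: step 12

Remark on the chemistry: the target has no stereocentre. Compounds 19–22 are racemic at the side-chain carbon, which becomes sp2 in step 11. The organometallic solutions (n-BuLi, LiN(i-Pr)2, LiN(SiMe3)2, compound 15) are taken as commercial.

Step 1
Reactants: 1 1,2,4,5-tetramethoxybenzene; 2 3-bromo-1-(triisopropylsilyl)indole
Product: 5 3-(2,3,5,6-tetramethoxyphenyl)-1-(triisopropylsilyl)indole, via aryllithium 3 (not isolated), via arylzinc chloride 4 (not isolated)
Conditions: n-BuLi, THF, 0 °C → rt; ZnCl2, THF; then 2, Pd(OAc)2 (cat.), SPhos, THF, 65 °C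
Reagents that add atoms: none
Why: Ortho-lithiation of 1 between two methoxy groups, transmetalation to zinc and Negishi coupling with a biarylphosphine-ligated palladium catalyst should tolerate the two ortho-methoxy groups, while the bulky N-silyl group keeps the indole C2–H inert.

Step 2
Reactants: 5 3-(2,3,5,6-tetramethoxyphenyl)-1-(triisopropylsilyl)indole
Product: 7 2,3,5,6-tetramethoxy-4-(1-triisopropylsilylindol-3-yl)benzaldehyde, via aryllithium 6 (not isolated)
Conditions: n-BuLi, TMEDA, THF, 0 °C; DMF, 0 °C → rt; then H2O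
Reagents that add atoms: N,N-dimethylformamide, CN(C)C=O
Why: The last ring C–H of 5 is flanked by two methoxy groups and should be removed by n-BuLi (directed ortho-metalation) faster than the silyl-shielded indole C2–H, and DMF formylates the aryllithium.

Step 3
Reactants: 7 2,3,5,6-tetramethoxy-4-(1-triisopropylsilylindol-3-yl)benzaldehyde; 8 diethyl {2-[methoxy(methyl)amino]-2-oxoethyl}phosphonate
Product: 9 (E)-N-methoxy-N-methyl-3-[2,3,5,6-tetramethoxy-4-(1-triisopropylsilylindol-3-yl)phenyl]prop-2-enamide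
Conditions: NaH, THF, 0 °C → rt
Reagents that add atoms: none
Why: Horner–Wadsworth–Emmons olefination of the hindered, non-enolisable aldehyde with the stabilised phosphonate anion should give the E-acrylamide, and any Z isomer converges in step 4.

Step 4
Reactants: 9 (E)-N-methoxy-N-methyl-3-[2,3,5,6-tetramethoxy-4-(1-triisopropylsilylindol-3-yl)phenyl]prop-2-enamide; 10 p-toluenesulfonylmethyl isocyanide
Product: 11 N-methoxy-N-methyl-4-[2,3,5,6-tetramethoxy-4-(1-triisopropylsilylindol-3-yl)phenyl]-1H-pyrrole-3-carboxamide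
Conditions: t-BuOK, THF, −20 °C → rt
Reagents that add atoms: none
Why: In the van Leusen pyrrole synthesis, Michael addition of metalated isocyanide to the unsaturated Weinreb amide, ring closure onto the isocyanide carbon and loss of sulfinate fix the 3-carboxamide-4-aryl pattern, and the N–Si bond is shielded from the bulky alkoxide.

Step 5
Reactants: 11 N-methoxy-N-methyl-4-[2,3,5,6-tetramethoxy-4-(1-triisopropylsilylindol-3-yl)phenyl]-1H-pyrrole-3-carboxamide
Product: 12 tert-butyl 3-[methoxy(methyl)carbamoyl]-4-[2,3,5,6-tetramethoxy-4-(1-triisopropylsilylindol-3-yl)phenyl]pyrrole-1-carboxylate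
Conditions: Boc2O, DMAP (cat.), MeCN, rt
Reagents that add atoms: di-tert-butyl dicarbonate, CC(C)(C)OC(=O)OC(=O)OC(C)(C)C
Why: DMAP-catalysed N-acylation of the acidic pyrrole N–H installs the carbamate that directs step 6 and blocks N-alkylation in step 8.

Step 6
Reactants: 12 tert-butyl 3-[methoxy(methyl)carbamoyl]-4-[2,3,5,6-tetramethoxy-4-(1-triisopropylsilylindol-3-yl)phenyl]pyrrole-1-carboxylate
Product: 14 tert-butyl 2-iodo-3-[methoxy(methyl)carbamoyl]-4-[2,3,5,6-tetramethoxy-4-(1-triisopropylsilylindol-3-yl)phenyl]pyrrole-1-carboxylate, via pyrrol-2-yllithium 13 (not isolated)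
Conditions: LiN(i-Pr)2, THF, −78 °C; I2, −78 → −40 °C
Reagents that add atoms: iodine, II
Why: In this directed metalation C2–H lies between the carbamate and the carboxamide, which both bind lithium and acidify it, so deprotonation should occur there and not at C5 (electrophilic iodination would go to C5), and iodine traps the anion at −78 °C before the carbamate can migrate.

Step 7
Reactants: 14 tert-butyl 2-iodo-3-[methoxy(methyl)carbamoyl]-4-[2,3,5,6-tetramethoxy-4-(1-triisopropylsilylindol-3-yl)phenyl]pyrrole-1-carboxylate; 15 bromo(2-ethoxy-2-oxoethyl)zinc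
Product: 16 tert-butyl 2-(2-ethoxy-2-oxoethyl)-3-[methoxy(methyl)carbamoyl]-4-[2,3,5,6-tetramethoxy-4-(1-triisopropylsilylindol-3-yl)phenyl]pyrrole-1-carboxylate
Conditions: Pd2(dba)3 (cat.), XPhos, THF, 50 °C
Reagents that add atoms: none
Why: Negishi-type α-arylation of a Reformatsky reagent (oxidative addition into C–I, transmetalation of the zinc enolate, reductive elimination) should proceed because the mild zinc enolate attacks neither the carbamate nor the Weinreb amide.

Step 8
Reactants: 16 tert-butyl 2-(2-ethoxy-2-oxoethyl)-3-[methoxy(methyl)carbamoyl]-4-[2,3,5,6-tetramethoxy-4-(1-triisopropylsilylindol-3-yl)phenyl]pyrrole-1-carboxylate; 17 1-bromo-3-methylbut-2-ene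
Product: 19 tert-butyl 2-(1-ethoxy-5-methyl-1-oxohex-4-en-2-yl)-3-[methoxy(methyl)carbamoyl]-4-[2,3,5,6-tetramethoxy-4-(1-triisopropylsilylindol-3-yl)phenyl]pyrrole-1-carboxylate (racemic), via lithium enolate 18 (not isolated)
Conditions: LiN(SiMe3)2, THF, −78 °C; 17, −78 → −20 °C
Reagents that add atoms: none
Why: Ester enolate alkylation (SN2) of the heteroaryl-activated methylene with the allylic bromide places the prenyl group on the future C7, and the new stereocentre forms as a racemate that is erased in step 11.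

Step 9
Reactants: 19 tert-butyl 2-(1-ethoxy-5-methyl-1-oxohex-4-en-2-yl)-3-[methoxy(methyl)carbamoyl]-4-[2,3,5,6-tetramethoxy-4-(1-triisopropylsilylindol-3-yl)phenyl]pyrrole-1-carboxylate (racemic)
Product: 20 tert-butyl 2-(1-ethoxy-5-methyl-1-oxohex-4-en-2-yl)-3-formyl-4-[2,3,5,6-tetramethoxy-4-(1-triisopropylsilylindol-3-yl)phenyl]pyrrole-1-carboxylate (racemic)
Conditions: Cp2Zr(H)Cl, THF, rt; then H2O, silica gel
Reagents that add atoms: none
Why: Hydrozirconation of the tertiary amide carbonyl gives a zirconium-bound hemiaminal that releases the aldehyde only on work-up, while the ester, the carbamate and the trisubstituted alkene react far more slowly, which is why C3 carries an amide and not an ester.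

Step 10
Reactants: 20 tert-butyl 2-(1-ethoxy-5-methyl-1-oxohex-4-en-2-yl)-3-formyl-4-[2,3,5,6-tetramethoxy-4-(1-triisopropylsilylindol-3-yl)phenyl]pyrrole-1-carboxylate (racemic)
Product: 22 2-{3-formyl-4-[4-(1H-indol-3-yl)-2,3,5,6-tetramethoxyphenyl]-1H-pyrrol-2-yl}-5-methylhex-4-enoic acid (racemic), via desilylated ester 21 (not isolated)
Conditions: Bu4NF, THF, 0 °C → rt; then LiOH, MeOH/H2O, 40 °C; then 1 M HCl to pH 4, 0 °C
Reagents that add atoms: lithium hydroxide, [Li+].[OH-]
Why: Fluoride cleaves the N–Si bond and hydroxide then saponifies the ethyl ester and removes the base-labile carbamate of the 3-formylpyrrole, with no acid used because an aldehyde and a prenyl group in this 1,6-relationship are prone to acid-induced carbonyl–ene cyclisation.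

Step 11
Reactants: 22 2-{3-formyl-4-[4-(1H-indol-3-yl)-2,3,5,6-tetramethoxyphenyl]-1H-pyrrol-2-yl}-5-methylhex-4-enoic acid (racemic)
Product: 24 1-acetyl-3-[4-(1-acetylindol-3-yl)-2,3,5,6-tetramethoxyphenyl]-7-(3-methylbut-2-enyl)pyrano[4,3-b]pyrrol-6(1H)-one, via N-unsubstituted pyranone 23 (not isolated)
Conditions: Ac2O, Et3N, DMAP (cat.), CH2Cl2, 0 °C → rt
Reagents that add atoms: acetic anhydride, CC(=O)OC(C)=O
Why: Mixed-anhydride cyclodehydration of the formyl acid (enol lactonisation, in which the side-chain stereocentre becomes sp2) is followed in the same flask by DMAP-catalysed N-acetylation of both N–H groups.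

Step 12
Reactants: 24 1-acetyl-3-[4-(1-acetylindol-3-yl)-2,3,5,6-tetramethoxyphenyl]-7-(3-methylbut-2-enyl)pyrano[4,3-b]pyrrol-6(1H)-one; 25 phenyl vinyl sulfoxide (racemic)
Product: 28 1-acetyl-3-[4-(1-acetylindol-3-yl)-2,3,5,6-tetramethoxyphenyl]-7-(3-methylbut-2-enyl)indole, via bridged cycloadduct 26 (not isolated), via dihydroindole sulfoxide 27 (not isolated)
Conditions: 25 (excess), NaHCO3, toluene, sealed tube, 120 °C
Reagents that add atoms: none
Why: The pyranone diene C4=C3a–C7a=C7 of 24, a masked pyrrole-2,3-quinodimethane, undergoes a thermal [4+2] cycloaddition with the vinyl sulfoxide that forms C4–C5 and C6–C7 and gives the bridged lactone 26; retro-[4+2] loss of CO2 then leads to dihydroindole 27, and syn-elimination of benzenesulfenic acid aromatises it to 28. The closest known reaction type is the Diels–Alder/decarboxylation sequence of 2-pyranones and of pyrano-fused pyrroles and indoles with alkynes or acetylene equivalents. The one ring closed is the six-membered carbocycle C3a–C4–C5–C6–C7–C7a, made by intermolecular cycloaddition in which both new bonds form in a single suprafacial event. The stereocentres that appear in 26 and 27 (C4, C7, the sulfinyl-bearing carbon and sulfur) are uncontrolled and all disappear on aromatisation, so none has to be set. The step needs site selectivity for the pyranone diene over the prenyl alkene and the indole C2=C3 bond, which the quinodimethane character of the diene and the gain of two aromatic rings should secure, whereas the orientation of the dienophile is irrelevant because both new carbons end as unsubstituted CH. The two N-acetyl groups, unlike a thermally labile carbamate, should survive 120 °C and keep both indole rings inert towards sulfenylation by PhSOH-derived species.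

Step 13
Reactants: 28 1-acetyl-3-[4-(1-acetylindol-3-yl)-2,3,5,6-tetramethoxyphenyl]-7-(3-methylbut-2-enyl)indole
Product: 29 2-(1-acetylindol-3-yl)-5-[1-acetyl-7-(3-methylbut-2-enyl)indol-3-yl]-3,6-dimethoxycyclohexa-2,5-diene-1,4-dione
Conditions: (NH4)2Ce(NO3)6, MeCN/H2O (3:1), 0 °C
Reagents that add atoms: water, O
Why: Oxidative demethylation by tetravalent cerium with ipso attack of water gives the para-quinone, which is the same compound whichever para pair of methoxy groups is lost, while the N-acetyl groups raise the oxidation potential of both indoles and the isolated trisubstituted alkene is not touched at 0 °C.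

Step 14
Reactants: 29 2-(1-acetylindol-3-yl)-5-[1-acetyl-7-(3-methylbut-2-enyl)indol-3-yl]-3,6-dimethoxycyclohexa-2,5-diene-1,4-dione
Product: 30 2-(1H-indol-3-yl)-3,6-dimethoxy-5-[7-(3-methylbut-2-enyl)-1H-indol-3-yl]cyclohexa-2,5-diene-1,4-dione (CNP0256613.0)
Conditions: K2CO3 (cat.), MeOH/THF, 0 °C → rt
Reagents that add atoms: none
Why: Base-catalysed methanolysis of the two N-acylindoles (activated amides) is fast, and methoxide exchange at the methoxy-bearing quinone carbons is degenerate in methanol, so the vinylogous ester groups survive where fluoride or hydroxide could demethylate them.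

Compound list
1 | 1,2,4,5-tetramethoxybenzene | COc1cc(OC)c(OC)cc1OC | starting material
2 | 3-bromo-1-(triisopropylsilyl)indole | CC(C)[Si](C(C)C)(C(C)C)n1cc(Br)c2ccccc12 | starting material
3 | (2,3,5,6-tetramethoxyphenyl)lithium (not isolated) | [Li]c1c(OC)c(OC)cc(OC)c1OC | intermediate
4 | chloro(2,3,5,6-tetramethoxyphenyl)zinc (not isolated) | Cl[Zn]c1c(OC)c(OC)cc(OC)c1OC | intermediate
5 | 3-(2,3,5,6-tetramethoxyphenyl)-1-(triisopropylsilyl)indole | COc1cc(OC)c(OC)c(-c2cn([Si](C(C)C)(C(C)C)C(C)C)c3ccccc23)c1OC | intermediate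
6 | [2,3,5,6-tetramethoxy-4-(1-triisopropylsilylindol-3-yl)phenyl]lithium (not isolated) | [Li]c1c(OC)c(OC)c(-c2cn([Si](C(C)C)(C(C)C)C(C)C)c3ccccc23)c(OC)c1OC | intermediate
7 | 2,3,5,6-tetramethoxy-4-(1-triisopropylsilylindol-3-yl)benzaldehyde | O=Cc1c(OC)c(OC)c(-c2cn([Si](C(C)C)(C(C)C)C(C)C)c3ccccc23)c(OC)c1OC | intermediate
8 | diethyl {2-[methoxy(methyl)amino]-2-oxoethyl}phosphonate | CCOP(=O)(CC(=O)N(C)OC)OCC | starting material
9 | (E)-N-methoxy-N-methyl-3-[2,3,5,6-tetramethoxy-4-(1-triisopropylsilylindol-3-yl)phenyl]prop-2-enamide | CON(C)C(=O)/C=C/c1c(OC)c(OC)c(-c2cn([Si](C(C)C)(C(C)C)C(C)C)c3ccccc23)c(OC)c1OC | intermediate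
10 | p-toluenesulfonylmethyl isocyanide | [C-]#[N+]CS(=O)(=O)c1ccc(C)cc1 | starting material
11 | N-methoxy-N-methyl-4-[2,3,5,6-tetramethoxy-4-(1-triisopropylsilylindol-3-yl)phenyl]-1H-pyrrole-3-carboxamide | CON(C)C(=O)c1c[nH]cc1-c1c(OC)c(OC)c(-c2cn([Si](C(C)C)(C(C)C)C(C)C)c3ccccc23)c(OC)c1OC | intermediate
12 | tert-butyl 3-[methoxy(methyl)carbamoyl]-4-[2,3,5,6-tetramethoxy-4-(1-triisopropylsilylindol-3-yl)phenyl]pyrrole-1-carboxylate | CON(C)C(=O)c1cn(C(=O)OC(C)(C)C)cc1-c1c(OC)c(OC)c(-c2cn([Si](C(C)C)(C(C)C)C(C)C)c3ccccc23)c(OC)c1OC | intermediate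
13 | 2-lithio derivative of 12 (not isolated) | CON(C)C(=O)c1c([Li])n(C(=O)OC(C)(C)C)cc1-c1c(OC)c(OC)c(-c2cn([Si](C(C)C)(C(C)C)C(C)C)c3ccccc23)c(OC)c1OC | intermediate
14 | tert-butyl 2-iodo-3-[methoxy(methyl)carbamoyl]-4-[2,3,5,6-tetramethoxy-4-(1-triisopropylsilylindol-3-yl)phenyl]pyrrole-1-carboxylate | CON(C)C(=O)c1c(I)n(C(=O)OC(C)(C)C)cc1-c1c(OC)c(OC)c(-c2cn([Si](C(C)C)(C(C)C)C(C)C)c3ccccc23)c(OC)c1OC | intermediate
15 | bromo(2-ethoxy-2-oxoethyl)zinc (commercial solution in THF) | CCOC(=O)C[Zn]Br | starting material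
16 | tert-butyl 2-(2-ethoxy-2-oxoethyl)-3-[methoxy(methyl)carbamoyl]-4-[2,3,5,6-tetramethoxy-4-(1-triisopropylsilylindol-3-yl)phenyl]pyrrole-1-carboxylate | CCOC(=O)Cc1c(C(=O)N(C)OC)c(-c2c(OC)c(OC)c(-c3cn([Si](C(C)C)(C(C)C)C(C)C)c4ccccc34)c(OC)c2OC)cn1C(=O)OC(C)(C)C | intermediate
17 | 1-bromo-3-methylbut-2-ene | CC(C)=CCBr | starting material
18 | lithium enolate of 16 (not isolated; enolate geometry undefined) | CCOC(O[Li])=Cc1c(C(=O)N(C)OC)c(-c2c(OC)c(OC)c(-c3cn([Si](C(C)C)(C(C)C)C(C)C)c4ccccc34)c(OC)c2OC)cn1C(=O)OC(C)(C)C | intermediate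
19 | tert-butyl 2-(1-ethoxy-5-methyl-1-oxohex-4-en-2-yl)-3-[methoxy(methyl)carbamoyl]-4-[2,3,5,6-tetramethoxy-4-(1-triisopropylsilylindol-3-yl)phenyl]pyrrole-1-carboxylate (racemic) | CCOC(=O)C(CC=C(C)C)c1c(C(=O)N(C)OC)c(-c2c(OC)c(OC)c(-c3cn([Si](C(C)C)(C(C)C)C(C)C)c4ccccc34)c(OC)c2OC)cn1C(=O)OC(C)(C)C | intermediate
20 | tert-butyl 2-(1-ethoxy-5-methyl-1-oxohex-4-en-2-yl)-3-formyl-4-[2,3,5,6-tetramethoxy-4-(1-triisopropylsilylindol-3-yl)phenyl]pyrrole-1-carboxylate (racemic) | CCOC(=O)C(CC=C(C)C)c1c(C=O)c(-c2c(OC)c(OC)c(-c3cn([Si](C(C)C)(C(C)C)C(C)C)c4ccccc34)c(OC)c2OC)cn1C(=O)OC(C)(C)C | intermediate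
21 | tert-butyl 2-(1-ethoxy-5-methyl-1-oxohex-4-en-2-yl)-3-formyl-4-[4-(1H-indol-3-yl)-2,3,5,6-tetramethoxyphenyl]pyrrole-1-carboxylate (racemic; not isolated) | CCOC(=O)C(CC=C(C)C)c1c(C=O)c(-c2c(OC)c(OC)c(-c3c[nH]c4ccccc34)c(OC)c2OC)cn1C(=O)OC(C)(C)C | intermediate
22 | 2-{3-formyl-4-[4-(1H-indol-3-yl)-2,3,5,6-tetramethoxyphenyl]-1H-pyrrol-2-yl}-5-methylhex-4-enoic acid (racemic) | OC(=O)C(CC=C(C)C)c1[nH]cc(-c2c(OC)c(OC)c(-c3c[nH]c4ccccc34)c(OC)c2OC)c1C=O | intermediate
23 | 3-[4-(1H-indol-3-yl)-2,3,5,6-tetramethoxyphenyl]-7-(3-methylbut-2-enyl)pyrano[4,3-b]pyrrol-6(1H)-one (not isolated) | O=C1OC=C2C(c3c(OC)c(OC)c(-c4c[nH]c5ccccc45)c(OC)c3OC)=CNC2=C1CC=C(C)C | intermediate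
24 | 1-acetyl-3-[4-(1-acetylindol-3-yl)-2,3,5,6-tetramethoxyphenyl]-7-(3-methylbut-2-enyl)pyrano[4,3-b]pyrrol-6(1H)-one | O=C1OC=C2C(c3c(OC)c(OC)c(-c4cn(C(C)=O)c5ccccc45)c(OC)c3OC)=CN(C(C)=O)C2=C1CC=C(C)C | intermediate
25 | phenyl vinyl sulfoxide (racemic) | C=CS(=O)c1ccccc1 | starting material
26 | bridged lactone cycloadduct of 24 and 25 (not isolated; mixture of regio- and stereoisomers, one regioisomer drawn, configuration undefined) | O=C1OC2C(S(=O)c3ccccc3)CC1(CC=C(C)C)c4c2c(-c5c(OC)c(OC)c(-c6cn(C(C)=O)c7ccccc67)c(OC)c5OC)cn4C(C)=O | intermediate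
27 | 1-acetyl-3-[4-(1-acetylindol-3-yl)-2,3,5,6-tetramethoxyphenyl]-7-(3-methylbut-2-enyl)-5-(phenylsulfinyl)-5,6-dihydroindole (not isolated; 5-sulfinyl regioisomer drawn, configuration undefined) | CC(=O)N1C=C(c2c(OC)c(OC)c(-c3cn(C(C)=O)c4ccccc34)c(OC)c2OC)C5=CC(S(=O)c6ccccc6)CC(CC=C(C)C)=C15 | intermediate
28 | 1-acetyl-3-[4-(1-acetylindol-3-yl)-2,3,5,6-tetramethoxyphenyl]-7-(3-methylbut-2-enyl)indole | CC(=O)n1cc(-c2c(OC)c(OC)c(-c3cn(C(C)=O)c4ccccc34)c(OC)c2OC)c2cccc(CC=C(C)C)c12 | intermediate
29 | 2-(1-acetylindol-3-yl)-5-[1-acetyl-7-(3-methylbut-2-enyl)indol-3-yl]-3,6-dimethoxycyclohexa-2,5-diene-1,4-dione | COC1=C(c2cn(C(C)=O)c3ccccc23)C(=O)C(OC)=C(c2cn(C(C)=O)c3c(CC=C(C)C)cccc23)C1=O | intermediate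
30 | 2-(1H-indol-3-yl)-3,6-dimethoxy-5-[7-(3-methylbut-2-enyl)-1H-indol-3-yl]cyclohexa-2,5-diene-1,4-dione (CNP0256613.0) | COC1=C(c2c[nH]c3ccccc23)C(=O)C(OC)=C(c2c[nH]c3c(CC=C(C)C)cccc23)C1=O | target

Total step count: 14. Longest linear sequence: 14 steps (fully linear from 1 and 2).

Steps most likely to fail

Step 12. The cycloaddition may be too slow for this weakly electron-poor dienophile, so that thermal decomposition or hydrolytic opening of the acylated enol lactone wins, or sulfenic acid by-products may attack the substrate. The fallback reverses the electronic demand. Starting from 24, heating with ethyl vinyl ether in a sealed tube (toluene, 110 °C) should give the bridged ethoxy lactone F1, which loses CO2 to the ethoxy-dihydroindole F2. Elimination of ethanol from F2, thermally or with a trace of pyridinium p-toluenesulfonate, gives 28, where the route is rejoined. Cycloaddition of 2-pyranones with enol ethers followed by loss of CO2 and alcohol is known chemistry.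

Step 11. N-Acetylation of the hindered, ambident pyranone nitrogen may be incomplete or compete with O-acylation, and the acylated lactone may ring-open on isolation. The fallback moves nitrogen protection behind the key step. Starting from 22, Ac2O alone in toluene at 50 °C should give the N-unsubstituted pyranone 23, which is isolated. Cycloaddition of 23 with 25 under the conditions of step 12 passes through the bridged sulfinyl lactone F3 and the N-unsubstituted sulfinyl-dihydroindole F4 to the free bis-indole F5. Acetylation of both indole nitrogens of F5 (Ac2O, Et3N, DMAP, CH2Cl2) gives 28, where the route is rejoined.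

Step 9. Hydrozirconation of the amide, which is flanked on both sides, may stall, or reduction may spill over to the carbamate or the ester. The fallback replaces reagent-controlled chemoselectivity by substrate control. Starting from 19, Bu4NF and then LiOH (conditions of step 10) should give, through the desilylated Weinreb amide ester F6, the Weinreb amide acid F7, in which the competing ester has become a carboxylate. Reduction of F7 with excess i-Bu2AlH (THF, −78 °C), which turns the Weinreb amide into a stable chelated hemiaminal and leaves the aluminium carboxylate alone, gives 22 after work-up at pH 4, where the route is rejoined.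

Further compounds
F1 | step 12 | bridged ethoxy lactone cycloadduct of 24 and ethyl vinyl ether (one regioisomer drawn, configuration undefined) | O=C1OC2C(OCC)CC1(CC=C(C)C)c3c2c(-c4c(OC)c(OC)c(-c5cn(C(C)=O)c6ccccc56)c(OC)c4OC)cn3C(C)=O
F2 | step 12 | 1-acetyl-3-[4-(1-acetylindol-3-yl)-2,3,5,6-tetramethoxyphenyl]-5-ethoxy-7-(3-methylbut-2-enyl)-5,6-dihydroindole (one regioisomer drawn, configuration undefined) | CC(=O)N1C=C(c2c(OC)c(OC)c(-c3cn(C(C)=O)c4ccccc34)c(OC)c2OC)C5=CC(OCC)CC(CC=C(C)C)=C15
F3 | step 11 | bridged sulfinyl lactone cycloadduct of 23 and 25 (one regioisomer drawn, configuration undefined) | O=C1OC2C(S(=O)c3ccccc3)CC1(CC=C(C)C)c4c2c(-c5c(OC)c(OC)c(-c6c[nH]c7ccccc67)c(OC)c5OC)c[nH]4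
F4 | step 11 | 3-[4-(1H-indol-3-yl)-2,3,5,6-tetramethoxyphenyl]-7-(3-methylbut-2-enyl)-5-(phenylsulfinyl)-5,6-dihydro-1H-indole (one regioisomer drawn, configuration undefined) | N1C=C(c2c(OC)c(OC)c(-c3c[nH]c4ccccc34)c(OC)c2OC)C5=CC(S(=O)c6ccccc6)CC(CC=C(C)C)=C15
F5 | step 11 | 3-[4-(1H-indol-3-yl)-2,3,5,6-tetramethoxyphenyl]-7-(3-methylbut-2-enyl)-1H-indole | COc1c(OC)c(-c2c[nH]c3c(CC=C(C)C)cccc23)c(OC)c(OC)c1-c1c[nH]c2ccccc12
F6 | step 9 | tert-butyl 2-(1-ethoxy-5-methyl-1-oxohex-4-en-2-yl)-4-[4-(1H-indol-3-yl)-2,3,5,6-tetramethoxyphenyl]-3-[methoxy(methyl)carbamoyl]pyrrole-1-carboxylate (racemic) | CCOC(=O)C(CC=C(C)C)c1c(C(=O)N(C)OC)c(-c2c(OC)c(OC)c(-c3c[nH]c4ccccc34)c(OC)c2OC)cn1C(=O)OC(C)(C)C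
F7 | step 9 | 2-{4-[4-(1H-indol-3-yl)-2,3,5,6-tetramethoxyphenyl]-3-[methoxy(methyl)carbamoyl]-1H-pyrrol-2-yl}-5-methylhex-4-enoic acid (racemic) | OC(=O)C(CC=C(C)C)c1[nH]cc(-c2c(OC)c(OC)c(-c3c[nH]c4ccccc34)c(OC)c2OC)c1C(=O)N(C)OC
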